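If you want to know where the catalyst sits in this flask once 30% of the E is converted, follow one catalyst molecule from fork to fork.

    E + L ⇌ L + X (K1 = 2.3, k1 = 297 L mol⁻¹ h⁻¹)
    L + X ⇌ L.X (K2 = 860 L mol⁻¹, k2 = 1520 L mol⁻¹ h⁻¹)
    J + L.X → L + G (k3 = 1110 L mol⁻¹ h⁻¹)
    E + J → E.J (k4 = 2.41 L mol⁻¹ h⁻¹)
    L ⇌ Q (K5 = 1.17, k5 = 1.15 h⁻¹)

E 15 mM; J 14.2 mM; L 58 µM

* the form that holds most of the catalyst when 30% of the E are converted (Q / L / L.X)
* its share of the catalyst then

My reckoning starts with a clock. If E and J simply reacted with each other, at nearly equal charges, 30% conversion would take about 11.9 h. The exchange of L and Q relaxes in 0.325 h, which is far shorter than that, so a molecule not bound to X has long since lost memory of which form it started in. The share of Q among the catalyst not held as L.X is then 53.9%, and Q's share of the whole catalyst is this number times what L.X leaves over. Since 1.17 is more than 1, Q outweighs L.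

Is that one number enough? Not quite: some catalyst sits in L.X. Take J as down by 30% as well. L.X then goes on with J at 11.0 h⁻¹, faster than it falls apart at 1.77 h⁻¹, so 86.1% of the molecules that enter it leave forward. For X, take an overestimate: the first step running unopposed with E as charged gives 1.41 mM. That puts [L.X]/[L] at 0.168 and Q at 50.1%. I therefore commit to Q, between 50.1% and 53.9%.

The forecast also names Q, with 52% and a narrower range of 50.5% to 53.5%, holding that “L.X stays small because J strips it quickly”.

The flask reaches 30% conversion after 9.53 h and then gives Q at 51.8%, with L at 44.1% and L.X at 4.02%. Q is the off-cycle form, standing outside the working round, so 51.8% of the catalyst is out of that round at this moment. The same flask at 250 h has L.X at 14.1%, and 53.9% of the remaining 85.9% comes to 46.3%, where the flask holds Q at 46.3%.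

(Its constants were chosen freely.)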